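**Strategy.** The target is disconnected across ring C. The C4 carbonyl lies between A-ring carbon C4a and C3, so it is taken from carbon monoxide. C3 and C2 come from a terminal alkyne that already carries the chromene B ring, and O1 from an acetoxy group ortho to iodine. One palladium-catalysed operation forms C4a–C4 and C4–C3 and then closes O1–C2, delivering the complete 6,8-diprenylflavone. Its precursor is the mirror-symmetric, hexasubstituted 2-iodo-4,6-diprenylphloroglucinol triacetate, assembled by three directed lithiations and a non-protic MOM-to-acetate exchange. The 3-hydroxyl is added afterwards by C3 lithiation–borylation–oxidation.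

Key step: step 11

Remark on stereochemistry: the target has no stereocentre and no stereogenic double bond, so it is one achiral compound and no asymmetric step is needed. The only stereocentre on the way (C4 of chromanol 16) is racemic and is destroyed in step 8.

Remark on the precursor: all three oxygens carry acetate so that the two oxygens flanking iodine stay equivalent. The MOM groups are exchanged for acetate on the iodoarene without protic acid, because acid could cause ipso-protodeiodination of the iodophloroglucinol and cyclisation of prenyl onto phenol.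

**Step 1**
Reactants: 1 phloroglucinol
Product: 2 1,3,5-tris(methoxymethoxy)benzene
Conditions: NaH, MOMCl, DMF, 0 °C → rt
Reagents that add atoms: chloromethyl methyl ether, COCCl
Why: Williamson-type O-alkylation of the phenoxides with the hard electrophile MOMCl should give the tris-acetal, whose three OMOM groups direct the ortho-metalations that follow.

**Step 2**
Reactants: 2 1,3,5-tris(methoxymethoxy)benzene; 3 prenyl bromide
Product: 5 1,3,5-tris(methoxymethoxy)-2-(3-methylbut-2-en-1-yl)benzene, via aryllithium 4 (not isolated)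
Conditions: n-BuLi, TMEDA, THF, 0 °C; then 3, −78 °C → rt
Reagents that add atoms: none
Why: Directed ortho-metalation at a ring C–H flanked by two OMOM groups, then SN2 alkylation of the aryllithium at the primary carbon of the allylic bromide, should install the first prenyl group regiospecifically.

**Step 3**
Reactants: 5 1,3,5-tris(methoxymethoxy)-2-(3-methylbut-2-en-1-yl)benzene; 3 prenyl bromide
Product: 7 1,3,5-tris(methoxymethoxy)-2,4-bis(3-methylbut-2-en-1-yl)benzene, via aryllithium 6 (not isolated)
Conditions: n-BuLi, TMEDA, THF, 0 °C; then 3, −78 °C → rt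
Reagents that add atoms: none
Why: A second directed ortho-metalation at one of the two equivalent ring C–H positions, each still between two OMOM groups and kinetically preferred over the benzylic–allylic CH2, followed by alkylation should give the 2,4-diprenyl arene.

**Step 4**
Reactants: 7 1,3,5-tris(methoxymethoxy)-2,4-bis(3-methylbut-2-en-1-yl)benzene
Product: 9 2-iodo-1,3,5-tris(methoxymethoxy)-4,6-bis(3-methylbut-2-en-1-yl)benzene, via aryllithium 8 (not isolated)
Conditions: n-BuLi, TMEDA, THF, 0 °C; then ICH2CH2I, −78 °C → rt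
Reagents that add atoms: 1,2-diiodoethane, ICCI
Why: Directed ortho-metalation of the last ring C–H and iodine transfer from 1,2-diiodoethane (ethene as leaving group) should place iodine by a nucleophilic route that spares the prenyl alkenes, which electrophilic iodination would not.

**Step 5**
Reactants: 9 2-iodo-1,3,5-tris(methoxymethoxy)-4,6-bis(3-methylbut-2-en-1-yl)benzene
Product: 12 2-iodo-4,6-bis(3-methylbut-2-en-1-yl)benzene-1,3,5-triyl triacetate, via tris-TMS ether 10 (not isolated), via triol 11 (not isolated)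
Conditions: TMSOTf, 2,2′-bipyridyl, MeCN, 0 °C → rt; MeOH, 0 °C; evaporate; then Ac2O, pyridine, DMAP (cat.), rt
Reagents that add atoms: acetic anhydride, CC(=O)OC(C)=O
Why: Silyl triflate–bipyridyl exchange should convert the aryl MOM ethers into aryl TMS ethers without protic acid, methanolysis then frees the air-sensitive triol, and DMAP-catalysed acylation caps it in the same flask as the storable triacetate.

**Step 6**
Reactants: 13 1-(4-bromo-2-hydroxyphenyl)ethan-1-one; 14 acetone
Product: 15 7-bromo-2,2-dimethylchroman-4-one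
Conditions: pyrrolidine, MeOH, reflux
Reagents that add atoms: none
Why: Kabbe condensation (amine-mediated aldol condensation of the acetophenone with acetone, then oxa-Michael closure by the ortho phenol) should give the 2,2-dimethylchromanone with bromine fixed at C7.

**Step 7**
Reactants: 15 7-bromo-2,2-dimethylchroman-4-one
Product: 16 7-bromo-2,2-dimethylchroman-4-ol (racemic)
Conditions: NaBH4, MeOH, 0 °C → rt
Reagents that add atoms: none
Why: Borohydride reduction of the aryl ketone should give the benzylic alcohol as a racemate, which is of no consequence because this centre is removed in step 8.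

**Step 8**
Reactants: 16 7-bromo-2,2-dimethylchroman-4-ol
Product: 17 7-bromo-2,2-dimethyl-2H-chromene
Conditions: p-TsOH·H2O (cat.), toluene, reflux (Dean–Stark)
Reagents that add atoms: none
Why: Acid-catalysed E1 dehydration through the benzylic cation, stabilised by the ortho ring oxygen, should give the 2H-chromene because the gem-dimethyl carbon blocks any other elimination.

**Step 9**
Reactants: 17 7-bromo-2,2-dimethyl-2H-chromene; 18 ethynyltrimethylsilane
Product: 19 [(2,2-dimethyl-2H-chromen-7-yl)ethynyl]trimethylsilane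
Conditions: PdCl2(PPh3)2 (cat.), CuI (cat.), Et3N–THF, 65 °C (sealed)
Reagents that add atoms: none
Why: Sonogashira coupling of the aryl bromide with the silyl-capped alkyne should form the aryl–alkynyl bond without touching the chromene alkene.

**Step 10**
Reactants: 19 [(2,2-dimethyl-2H-chromen-7-yl)ethynyl]trimethylsilane
Product: 20 7-ethynyl-2,2-dimethyl-2H-chromene
Conditions: K2CO3 (cat.), MeOH, rt
Reagents that add atoms: none
Why: Methoxide-catalysed protodesilylation of the alkynylsilane should release the terminal alkyne under conditions that leave the chromene intact.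

**Step 11**
Reactants: 12 2-iodo-4,6-bis(3-methylbut-2-en-1-yl)benzene-1,3,5-triyl triacetate; 20 7-ethynyl-2,2-dimethyl-2H-chromene; 21 carbon monoxide
Product: 24 2-(2,2-dimethyl-2H-chromen-7-yl)-5,7-dihydroxy-6,8-bis(3-methylbut-2-en-1-yl)-4H-chromen-4-one, via ynone 22 (not isolated), via enaminone 23 (not isolated)
Conditions: PdCl2(PPh3)2 (5 mol %), dppp (5 mol %), thiourea (5 mol %), Et2NH, DBU, CO (balloon), 40 °C, copper-free
Reagents that add atoms: none
Why: Pd(0) inserts into the C–I bond, CO inserts to give the aroyl–Pd species, and amine-assisted alkynyl transfer with reductive elimination gives ynone 22 (C4a–C4 and C4–C3), after which diethylamine cleaves the acetates and adds to the ynone to give β-aminoenone 23. The freed ortho phenoxide attacks the amine-bearing carbon and expels diethylamine (addition–elimination), forming O1–C2 in a six-membered (6-endo) closure of the γ-pyrone ring C. The closest known reaction type is the Pd/thiourea/dppp-catalysed carbonylative annulation of o-iodophenol acetates with terminal arylacetylenes to flavones. No stereocentre is created. The step needs carbonylative rather than direct alkynylation, which copper-free conditions under CO should favour, and 6-endo rather than 5-exo closure (aurone), which the enaminone pathway with a secondary amine enforces. The two acetoxy groups flanking iodine are mirror-related, so either gives the same flavone, and the fully substituted ring offers no other coupling site.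

**Step 12**
Reactants: 24 3-deoxy derivative of the target
Product: 25 2-(2,2-dimethyl-2H-chromen-7-yl)-5,7-bis(methoxymethoxy)-6,8-bis(3-methylbut-2-en-1-yl)-4H-chromen-4-one
Conditions: NaH, MOMCl, DMF, 0 °C → rt
Reagents that add atoms: chloromethyl methyl ether, COCCl
Why: Williamson-type O-alkylation, in which sodium hydride breaks the 5-OH···O=C4 hydrogen bond, should cap both phenols, including the chelated one, ahead of the strong-base step.

**Step 13**
Reactants: 25 5,7-bis(methoxymethoxy)flavone
Product: 28 2-(2,2-dimethyl-2H-chromen-7-yl)-3-hydroxy-5,7-bis(methoxymethoxy)-6,8-bis(3-methylbut-2-en-1-yl)-4H-chromen-4-one, via 3-lithioflavone 26 (not isolated), via boronate 27 (not isolated)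
Conditions: LDA (commercial solution), THF, −78 °C; B(OMe)3, −78 → 0 °C; then 30 % H2O2, aq. NaHCO3, 0 °C
Reagents that add atoms: hydrogen peroxide, OO
Why: Vinylic deprotonation at C3 (the only sp2 C–H next to the C4 carbonyl, assisted by lithium chelation to C4=O), borate trapping and oxidative 1,2-migration of the boronate (lithiation–borylation–oxidation) should give the 3-hydroxyflavone, and bicarbonate-buffered peroxide does not epoxidise trisubstituted alkenes.

**Step 14**
Reactants: 28 3-hydroxy-5,7-bis(methoxymethoxy)flavone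
Product: 29 2-(2,2-dimethyl-2H-chromen-7-yl)-3,5,7-trihydroxy-6,8-bis(3-methylbut-2-en-1-yl)-4H-chromen-4-one
Conditions: 2 M aq. HCl (cat. amount), MeOH–THF, rt → 40 °C
Reagents that add atoms: none
Why: Acid-catalysed transacetalisation of the two aryl MOM ethers to dimethoxymethane should free the 5- and 7-hydroxyls, and dilute acid at low temperature should be too weak to protonate the prenyl and chromene alkenes.

**Compound list**

1 | phloroglucinol (benzene-1,3,5-triol) | Oc1cc(O)cc(O)c1 | starting material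
2 | 1,3,5-tris(methoxymethoxy)benzene | COCOc1cc(OCOC)cc(OCOC)c1 | intermediate
3 | prenyl bromide (1-bromo-3-methylbut-2-ene) | CC(C)=CCBr | starting material
4 | [2,4,6-tris(methoxymethoxy)phenyl]lithium, formed in situ | [Li]c1c(OCOC)cc(OCOC)cc1OCOC | intermediate
5 | 1,3,5-tris(methoxymethoxy)-2-(3-methylbut-2-en-1-yl)benzene | COCOc1cc(OCOC)c(CC=C(C)C)c(OCOC)c1 | intermediate
6 | [2,4,6-tris(methoxymethoxy)-3-(3-methylbut-2-en-1-yl)phenyl]lithium, formed in situ | [Li]c1c(OCOC)cc(OCOC)c(CC=C(C)C)c1OCOC | intermediate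
7 | 1,3,5-tris(methoxymethoxy)-2,4-bis(3-methylbut-2-en-1-yl)benzene | COCOc1cc(OCOC)c(CC=C(C)C)c(OCOC)c1CC=C(C)C | intermediate
8 | [2,4,6-tris(methoxymethoxy)-3,5-bis(3-methylbut-2-en-1-yl)phenyl]lithium, formed in situ | [Li]c1c(OCOC)c(CC=C(C)C)c(OCOC)c(CC=C(C)C)c1OCOC | intermediate
9 | 2-iodo-1,3,5-tris(methoxymethoxy)-4,6-bis(3-methylbut-2-en-1-yl)benzene | COCOc1c(I)c(OCOC)c(CC=C(C)C)c(OCOC)c1CC=C(C)C | intermediate
10 | 2-iodo-4,6-bis(3-methylbut-2-en-1-yl)-1,3,5-tris(trimethylsilyloxy)benzene, formed in situ | C[Si](C)(C)Oc1c(I)c(O[Si](C)(C)C)c(CC=C(C)C)c(O[Si](C)(C)C)c1CC=C(C)C | intermediate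
11 | 2-iodo-4,6-bis(3-methylbut-2-en-1-yl)benzene-1,3,5-triol, formed in situ | Oc1c(I)c(O)c(CC=C(C)C)c(O)c1CC=C(C)C | intermediate
12 | 2-iodo-4,6-bis(3-methylbut-2-en-1-yl)benzene-1,3,5-triyl triacetate | CC(=O)Oc1c(I)c(OC(C)=O)c(CC=C(C)C)c(OC(C)=O)c1CC=C(C)C | intermediate
13 | 1-(4-bromo-2-hydroxyphenyl)ethan-1-one | CC(=O)c1ccc(Br)cc1O | starting material
14 | acetone | CC(C)=O | starting material
15 | 7-bromo-2,2-dimethylchroman-4-one | CC1(C)CC(=O)c2ccc(Br)cc2O1 | intermediate
16 | 7-bromo-2,2-dimethylchroman-4-ol, racemic | CC1(C)CC(O)c2ccc(Br)cc2O1 | intermediate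
17 | 7-bromo-2,2-dimethyl-2H-chromene | CC1(C)C=Cc2ccc(Br)cc2O1 | intermediate
18 | ethynyltrimethylsilane | C#C[Si](C)(C)C | starting material
19 | [(2,2-dimethyl-2H-chromen-7-yl)ethynyl]trimethylsilane | CC1(C)C=Cc2ccc(C#C[Si](C)(C)C)cc2O1 | intermediate
20 | 7-ethynyl-2,2-dimethyl-2H-chromene | C#Cc1ccc2c(c1)OC(C)(C)C=C2 | intermediate
21 | carbon monoxide | [C-]#[O+] | starting material
22 | 2-[3-(2,2-dimethyl-2H-chromen-7-yl)prop-2-ynoyl]-4,6-bis(3-methylbut-2-en-1-yl)benzene-1,3,5-triyl triacetate, formed in situ | CC(=O)Oc1c(C(=O)C#Cc2ccc3c(c2)OC(C)(C)C=C3)c(OC(C)=O)c(CC=C(C)C)c(OC(C)=O)c1CC=C(C)C | intermediate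
23 | (E)-3-(diethylamino)-3-(2,2-dimethyl-2H-chromen-7-yl)-1-[2,4,6-trihydroxy-3,5-bis(3-methylbut-2-en-1-yl)phenyl]prop-2-en-1-one, formed in situ | CCN(CC)/C(=C/C(=O)c1c(O)c(CC=C(C)C)c(O)c(CC=C(C)C)c1O)c1ccc2c(c1)OC(C)(C)C=C2 | intermediate
24 | 2-(2,2-dimethyl-2H-chromen-7-yl)-5,7-dihydroxy-6,8-bis(3-methylbut-2-en-1-yl)-4H-chromen-4-one | CC(C)=CCc1c(O)c(CC=C(C)C)c2oc(-c3ccc4c(c3)OC(C)(C)C=C4)cc(=O)c2c1O | intermediate
25 | 2-(2,2-dimethyl-2H-chromen-7-yl)-5,7-bis(methoxymethoxy)-6,8-bis(3-methylbut-2-en-1-yl)-4H-chromen-4-one | CC(C)=CCc1c(OCOC)c(CC=C(C)C)c2oc(-c3ccc4c(c3)OC(C)(C)C=C4)cc(=O)c2c1OCOC | intermediate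
26 | 3-lithio derivative of 25, formed in situ | CC(C)=CCc1c(OCOC)c(CC=C(C)C)c2oc(-c3ccc4c(c3)OC(C)(C)C=C4)c([Li])c(=O)c2c1OCOC | intermediate
27 | dimethyl [2-(2,2-dimethyl-2H-chromen-7-yl)-5,7-bis(methoxymethoxy)-6,8-bis(3-methylbut-2-en-1-yl)-4-oxo-4H-chromen-3-yl]boronate, formed in situ | CC(C)=CCc1c(OCOC)c(CC=C(C)C)c2oc(-c3ccc4c(c3)OC(C)(C)C=C4)c(B(OC)OC)c(=O)c2c1OCOC | intermediate
28 | 2-(2,2-dimethyl-2H-chromen-7-yl)-3-hydroxy-5,7-bis(methoxymethoxy)-6,8-bis(3-methylbut-2-en-1-yl)-4H-chromen-4-one | CC(C)=CCc1c(OCOC)c(CC=C(C)C)c2oc(-c3ccc4c(c3)OC(C)(C)C=C4)c(O)c(=O)c2c1OCOC | intermediate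
29 | 2-(2,2-dimethyl-2H-chromen-7-yl)-3,5,7-trihydroxy-6,8-bis(3-methylbut-2-en-1-yl)-4H-chromen-4-one | CC(C)=CCc1c(O)c(CC=C(C)C)c2oc(-c3ccc4c(c3)OC(C)(C)C=C4)c(O)c(=O)c2c1O | target

**Totals**

Total step count: 14.
Longest linear sequence: 9 steps (steps 1–5 and 11–14, from phloroglucinol).

**Steps most likely to fail**

1. Step 11. Oxidative addition into the doubly ortho-flanked C–I bond may be slow. Acetate aminolysis to a polyphenolate, aminocarbonylation to the diethylamide or direct (non-carbonylative) alkynylation could then overtake the carbonylative coupling. The fallback builds the same three bonds stepwise without palladium. It sets out from 7 and 20 and comes back at 24. Alkyne 20 is deprotonated (n-BuLi, THF, −78 °C) to the lithium acetylide F1 and formylated with DMF (quench into aq. KH2PO4) to give 3-(2,2-dimethyl-2H-chromen-7-yl)prop-2-ynal F2. Aryllithium 8, generated from 7 as in step 4, adds to the aldehyde to give the racemic propargylic alcohol F3. MnO2 in CH2Cl2 oxidises it to the tris-MOM ynone F4. Diethylamine in ethanol adds to give the tris-MOM enaminone F5. Dilute HCl in methanol then removes the MOM groups to give 23, whose ortho phenol displaces diethylamine and closes ring C to give 24.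

2. Step 13. LDA may remove a benzylic–allylic proton of a prenyl group or attack the pyrone instead of metalating C3 cleanly, and the peroxide stage may over-oxidise the electron-rich flavonol. The fallback generates the C3 nucleophile by conjugate reduction instead of deprotonation. It sets out from 25 and comes back at 28. K-Selectride (THF, −78 °C) adds hydride to C2 and gives the potassium flavanone enolate F6. This is hydroxylated in the same flask with 2-(phenylsulfonyl)-3-phenyloxaziridine to give the racemic trans-3-hydroxyflavanone F7. Dess–Martin periodinane oxidises the carbinol to the 3,4-dione, which enolises towards C2 and is flavonol 28.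

3. Step 14. Under protic acid the freed 5- and 7-hydroxyls may cyclise onto protonated prenyl groups (dimethylchroman formation), or methanol may add across the chromene double bond, before the hindered 7-O-MOM is fully cleaved. The fallback replaces acid-labile by fluoride-labile protection. It sets out from 24 and comes back at 29. TBSOTf and 2,6-lutidine in CH2Cl2 give the 5,7-bis(tert-butyldimethylsilyl) ether F8. The sequence of step 13 (LDA, then B(OMe)3, then buffered H2O2) passes through the 3-lithio species F9 and the boronate F10 to the bis-silyl flavonol F11. TBAF buffered with acetic acid in THF then gives 29 without any acid treatment.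

**Further compounds**

F1 | step 11 | lithium (2,2-dimethyl-2H-chromen-7-yl)acetylide | [Li]C#Cc1ccc2c(c1)OC(C)(C)C=C2
F2 | step 11 | 3-(2,2-dimethyl-2H-chromen-7-yl)prop-2-ynal | O=CC#Cc1ccc2c(c1)OC(C)(C)C=C2
F3 | step 11 | 3-(2,2-dimethyl-2H-chromen-7-yl)-1-[2,4,6-tris(methoxymethoxy)-3,5-bis(3-methylbut-2-en-1-yl)phenyl]prop-2-yn-1-ol, racemic | COCOc1c(C(O)C#Cc2ccc3c(c2)OC(C)(C)C=C3)c(OCOC)c(CC=C(C)C)c(OCOC)c1CC=C(C)C
F4 | step 11 | 3-(2,2-dimethyl-2H-chromen-7-yl)-1-[2,4,6-tris(methoxymethoxy)-3,5-bis(3-methylbut-2-en-1-yl)phenyl]prop-2-yn-1-one | COCOc1c(C(=O)C#Cc2ccc3c(c2)OC(C)(C)C=C3)c(OCOC)c(CC=C(C)C)c(OCOC)c1CC=C(C)C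
F5 | step 11 | (E)-3-(diethylamino)-3-(2,2-dimethyl-2H-chromen-7-yl)-1-[2,4,6-tris(methoxymethoxy)-3,5-bis(3-methylbut-2-en-1-yl)phenyl]prop-2-en-1-one | CCN(CC)/C(=C/C(=O)c1c(OCOC)c(CC=C(C)C)c(OCOC)c(CC=C(C)C)c1OCOC)c1ccc2c(c1)OC(C)(C)C=C2
F6 | step 13 | potassium 2-(2,2-dimethyl-2H-chromen-7-yl)-5,7-bis(methoxymethoxy)-6,8-bis(3-methylbut-2-en-1-yl)-2H-chromen-4-olate, racemic | [K+].[O-]C1=CC(c2ccc3c(c2)OC(C)(C)C=C3)Oc2c(CC=C(C)C)c(OCOC)c(CC=C(C)C)c(OCOC)c21
F7 | step 13 | rac-(2R,3R)-2-(2,2-dimethyl-2H-chromen-7-yl)-3-hydroxy-5,7-bis(methoxymethoxy)-6,8-bis(3-methylbut-2-en-1-yl)chroman-4-one (trans, one enantiomer drawn) | CC1(C)C=Cc2ccc(cc2O1)[C@@H]1[C@H](C(=O)c2c(OCOC)c(CC=C(C)C)c(OCOC)c(CC=C(C)C)c2O1)O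
F8 | step 14 | 5,7-bis(tert-butyldimethylsilyloxy)-2-(2,2-dimethyl-2H-chromen-7-yl)-6,8-bis(3-methylbut-2-en-1-yl)-4H-chromen-4-one | CC(C)=CCc1c(O[Si](C)(C)C(C)(C)C)c(CC=C(C)C)c2oc(-c3ccc4c(c3)OC(C)(C)C=C4)cc(=O)c2c1O[Si](C)(C)C(C)(C)C
F9 | step 14 | 3-lithio derivative of F8 | CC(C)=CCc1c(O[Si](C)(C)C(C)(C)C)c(CC=C(C)C)c2oc(-c3ccc4c(c3)OC(C)(C)C=C4)c([Li])c(=O)c2c1O[Si](C)(C)C(C)(C)C
F10 | step 14 | dimethyl [5,7-bis(tert-butyldimethylsilyloxy)-2-(2,2-dimethyl-2H-chromen-7-yl)-6,8-bis(3-methylbut-2-en-1-yl)-4-oxo-4H-chromen-3-yl]boronate | CC(C)=CCc1c(O[Si](C)(C)C(C)(C)C)c(CC=C(C)C)c2oc(-c3ccc4c(c3)OC(C)(C)C=C4)c(B(OC)OC)c(=O)c2c1O[Si](C)(C)C(C)(C)C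
F11 | step 14 | 5,7-bis(tert-butyldimethylsilyloxy)-2-(2,2-dimethyl-2H-chromen-7-yl)-3-hydroxy-6,8-bis(3-methylbut-2-en-1-yl)-4H-chromen-4-one | CC(C)=CCc1c(O[Si](C)(C)C(C)(C)C)c(CC=C(C)C)c2oc(-c3ccc4c(c3)OC(C)(C)C=C4)c(O)c(=O)c2c1O[Si](C)(C)C(C)(C)C
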